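## Analysis of the target

The target is a 2,3-dihydrobenzofuran-6(5H)-one. A dihydrofuran ring B (O1, C2, C3, C3a, C7a) is fused to a six-membered ring A (C3a, C4, C5, C6, C7, C7a). Ring A is not aromatic: it is a linearly conjugated dienone (C4=C3a, C7=C7a, C6=O) whose sixth atom, C5, is quaternary and carries an allyl and a methoxy group.

There are three stereocentres. C2 (S, 3,4,5-trimethoxyphenyl) and C3 (S, methyl) are adjacent and trans on ring B. C5 (R) sits on ring A, separated from C3 by the sp2 carbons C3a and C4, so the ring B substituents cannot be expected to steer a reagent at C5.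

Ring A is the sensitive part. C5–CH2–CH=CH2 together with C4=C3a is a 1,5-diene, so heat can move the allyl group from C5 to C3a by a [3,3] shift. Acid can trigger allyl migration with aromatisation, and O1–C7a=C7–C6=O is a vinylogous ester. The C2–O1 bond is a benzylic aryl ether that strong acid or hydrogenolysis can break.

The synthesis is hard in two places: fixing the trans C2/C3 pair in absolute terms, and creating the C5 quaternary centre late, under mild conditions, without help from the rest of the molecule.

The strategy rests on the C2–C3 bond of ring B. C2 is a benzylic ether carbon (bonded to O1 and to the trimethoxyphenyl ring) and C3 is bonded to C3a. A carbene centred at C3 of an aryl acetate can therefore insert into a C2–H bond of an aryl 3,4,5-trimethoxybenzyl ether and close ring B in one step. Ring A is carried through this chemistry as a protected catechol and becomes the 5,6-quinone, the electrophile for the allyl group, only near the end.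

## Retrosynthetic reasoning

**18 to 17 (O–CH3 at C5).** The methoxy oxygen at C5 is what remains of a ring A carbonyl, so the methyl group can only go on after C5 has received its allyl group. Cutting O–CH3 leaves tertiary ketol 17. The forward alkylation should avoid a free alkoxide: an alkoxide at C5, with the allyl group on the same carbon and C4=C3a next to it, is set up for an anionic oxy-Cope shift.

**17 to 15 and 16 (C5–allyl).** Cutting C5–CH2 reveals quinone 15, whose two carbonyl groups differ. C6=O belongs to the vinylogous ester O1–C7a=C7–C6=O and is deactivated; C5=O is conjugated only with C4=C3a and is the more electrophilic. Allylboronate 16 is chosen because its closed six-membered transition state forces 1,2-addition at a carbonyl carbon (no attack at C3a or C7) and because boron can be made chiral by exchange with a chiral diol. The forward step must fix C5 as R by catalyst control.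

**15 to 13 (oxidation level and protection of ring A).** Quinone 15 goes back to catechol 14 and this to bis(methoxymethyl) ether 13. Ring A thus stays aromatic and inert through every C–C bond formation, base and hydride step. Acetal protection survives carbene, alkoxide and hydride chemistry and has no C–H bond within intramolecular reach of the carbene. It is removed without hydrogenolysis (which would endanger C2–O1) and without Lewis acids strong enough to attack the aryl methyl ethers.

**13 to 10 (C3 methyl as an ester).** The C3 methyl carbon is traced back through tosylate 12 and alcohol 11 to the ester carbon of 10. No skeletal bond is cut. An ester at C3 is needed for the next two disconnections: it acidifies C3–H and, as acceptor group, tames the carbene.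

**10 to 9 (configuration at C3).** Trans ester 10 is the thermodynamic isomer and is related to cis ester 9 by enolisation at C3. The ring-forming step therefore only has to set C2.

**9 to 8 (C2–C3, ring B).** This is the central cut. C2–C3 is the only bond of ring B whose cleavage leaves the two halves joined by a plain ether link and turns C2 into a prochiral CH2, so the stereocentre is created in the ring closure itself. Cutting O1–C2 or O1–C7a would instead demand an open-chain precursor that already holds both stereocentres. One ring, one C–C bond and the absolute configuration at C2 are gained from diazo ester 8. The forward reaction needs a chiral dirhodium carboxylate to select one of the two benzylic hydrogens.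

**8 to 5 and 6.** The diazo group comes from the benzylic CH2 of aryl acetate 7 by diazo transfer. The O–CH2 bond of 7 is cut to phenol 5 and benzyl chloride 6, a plain phenoxide alkylation.

**5 to 1.** The phenolic oxygen ortho to the acetate chain is the only ring substituent missing in commercial catechol ester 1. An oxidative closure of the free catechol acid onto its own quinone would look shorter. It is not used, because such 4-alkyl quinones tautomerise to quinone methides and the trioxygenated lactone would be oxidised further. The oxygen is instead introduced by reliable steps: protection to 2, bromination para to an acetal oxygen to give 3, borylation to 4 and oxidation to 5.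

## Alternatives that were turned down

**Alternative 1:** Ring A is assembled from open-chain pieces by cutting C6–C7, C3a–C7a and C5–C6.
- Forward key step: acid chloride A2 is dehydrochlorinated by a tertiary amine to a vinylketene that already carries C5 with its allyl and methoxy groups. [2+2] addition of ethoxyethyne A3 gives a cyclobutenone, which opens in a four-electron electrocyclic step and recloses in a six-electron step to dienone A1. Later the freed C2 hydroxyl displaces ethoxide at C7a.
- For it: the route is convergent and the quaternary carbon arrives complete, with no quinone and no late O-methylation. On this point it is stronger than the chosen route.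
- Against it: C5 becomes stereogenic only in the electrocyclisation, where the sole chiral information sits in the side chain outside the ring, so a mixture of C5 epimers is to be expected. The ring opening usually needs heat, which A1 (an allyl dienone open to the Cope shift) tolerates poorly. A2 itself needs a long linear synthesis with two adjacent open-chain stereocentres.
- Comparison: the chosen route offers a catalyst handle on both C2 and C5 and a shorter way to the ring B stereocentres.

**Alternative 2:** O1–C7a is cut, leading to open-chain catechol A5 with a free C2 hydroxyl.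
- Forward key step: a periodate oxidant turns A5 into its ortho-quinone, the hydroxyl adds to the carbon that becomes C7a, and reoxidation in the same flask gives quinone A4, the same compound as 15.
- For it: this is the shortest way to the quinone and needs no protecting groups on ring A. In step economy of the endgame it is stronger than the chosen route.
- Against it: all stereochemical work is shifted to A5, whose neighbouring benzylic carbinol and benzylic methine must be built in an open chain. The closure pits a neutral secondary alcohol against fast side reactions of a 4-alkyl ortho-quinone (tautomerisation through the benzylic C–H, which would erase C3, and addition of water), and two oxidations must be controlled in one pot.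
- Comparison: the chosen route closes ring B before any quinone exists, so 15 only has to survive one step.

**Alternative 3:** C3–C3a is cut in the sense of a ring contraction of chromanone A7.
- Forward key step: a diacetoxyiodoarene with an orthoformate and strong acid attacks the enol ether of A7 at C3 anti to the 2-aryl group. The fused aryl carbon then migrates from C4 to C3, and the old carbonyl carbon ends as the methyl ester of A6.
- For it: A6 is obtained directly as the trans ester, so C3 is set stereospecifically from C2 and no epimerisation step is needed. No diazo compound and no precious metal are used. Here it is stronger than the chosen route.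
- Against it: the absolute configuration must already be present in A7. 2-Arylchromanones racemise by ring opening to the chalcone under just such acidic conditions. The electron-rich trimethoxyphenyl group favours the competing migration of the C2 aryl group and dehydrogenation. The methoxy/benzyloxy pattern of A6 would later need an oxidative demethylation to reach a quinone.
- Comparison: the chosen route pays one epimerisation step but creates C2 under catalyst control in a substrate with no racemisation pathway.

Key step: step 6

Assumption: the sense of induction written for Rh2(R-PTTL)4 at C2 and for (S)-3,3′-dibromo-BINOL at C5 is taken by analogy with simpler substrates; both catalysts exist in either enantiomeric form, and the enantiomer that gives 2S, respectively 5R, is the one meant.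

Assumption: diisopropyl allylboronate 16 is taken as a purchasable reagent; it is otherwise one step from allylmagnesium bromide and triisopropyl borate.

## Route

**Step 1**
Reactants: 1 methyl 2-(3,4-dihydroxyphenyl)acetate
Product: 2 methyl 2-[3,4-bis(methoxymethoxy)phenyl]acetate
Conditions: MOMCl, iPr2NEt, CH2Cl2, 0 °C → rt
Reagents that add atoms: chloromethyl methyl ether, COCCl
Why: O-alkylation of both phenols by the α-chloro ether under amine base (MOM protection); the ester and its benzylic CH2 are not touched by the hindered amine.

**Step 2**
Reactants: 2 methyl 2-[3,4-bis(methoxymethoxy)phenyl]acetate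
Product: 3 methyl 2-[2-bromo-4,5-bis(methoxymethoxy)phenyl]acetate
Conditions: NBS, MeCN, 0 °C → rt, dark
Reagents that add atoms: N-bromosuccinimide, O=C1CCC(=O)N1Br
Why: Electrophilic aromatic bromination; the position ortho to the side chain is the only free one that is para to an oxygen donor and not flanked by two substituents, as is usual for 3,4-dialkoxyphenylacetates. Polar, non-radical conditions avoid bromination of the benzylic CH2.

**Step 3**
Reactants: 3 methyl 2-[2-bromo-4,5-bis(methoxymethoxy)phenyl]acetate
Product: 5 methyl 2-[2-hydroxy-4,5-bis(methoxymethoxy)phenyl]acetate, via arylboronic pinacol ester 4 (not isolated)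
Conditions: B2pin2, PdCl2(dppf), KOAc, 1,4-dioxane, 85 °C; then 30% aq. H2O2, NaHCO3, THF, 0 °C → rt
Reagents that add atoms: bis(pinacolato)diboron, CC1(C)OB(OC1(C)C)B1OC(C)(C)C(C)(C)O1 (boryl group of 4); hydrogen peroxide, OO (phenol oxygen of 5)
Why: Miyaura borylation followed by oxidation of the C–B bond (aryl shift from boron to oxygen in the peroxoborate). Acetate base and bicarbonate-buffered peroxide spare the methyl ester and the acetals, and cold, near-neutral work-up keeps the new phenol from lactonising onto the ester.

**Step 4**
Reactants: 5 methyl 2-[2-hydroxy-4,5-bis(methoxymethoxy)phenyl]acetate; 6 3,4,5-trimethoxybenzyl chloride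
Product: 7 methyl 2-[4,5-bis(methoxymethoxy)-2-(3,4,5-trimethoxybenzyloxy)phenyl]acetate
Conditions: K2CO3, nBu4NI (cat.), DMF, rt
Reagents that add atoms: none
Why: Williamson ether synthesis; carbonate deprotonates only the phenol, and alkylation of the phenoxide by the benzylic halide at room temperature outruns lactonisation, as is routine for methyl 2-hydroxyphenylacetates.

**Step 5**
Reactants: 7 methyl 2-[4,5-bis(methoxymethoxy)-2-(3,4,5-trimethoxybenzyloxy)phenyl]acetate
Product: 8 methyl 2-diazo-2-[4,5-bis(methoxymethoxy)-2-(3,4,5-trimethoxybenzyloxy)phenyl]acetate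
Conditions: p-ABSA, DBU, MeCN, 0 °C → rt
Reagents that add atoms: 4-acetamidobenzenesulfonyl azide, CC(=O)Nc1ccc(cc1)S(=O)(=O)N=[N+]=[N-]
Why: Regitz diazo transfer to the benzylic ester carbon; aryl acetates are acidic enough for direct transfer with an amidine base, and the product is a donor/acceptor diazo ester stable enough to purify.

**Step 6**
Reactants: 8 methyl 2-diazo-2-[4,5-bis(methoxymethoxy)-2-(3,4,5-trimethoxybenzyloxy)phenyl]acetate
Product: 9 methyl (2S,3R)-5,6-bis(methoxymethoxy)-2-(3,4,5-trimethoxyphenyl)-2,3-dihydrobenzofuran-3-carboxylate (cis)
Conditions: Rh2(R-PTTL)4 (1 mol%), toluene, −60 °C, slow addition of 8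
Reagents that add atoms: none
Why: The dirhodium tetrakis[N-phthaloyl-(R)-tert-leucinate] decomposes 8 with loss of nitrogen to an electrophilic rhodium carbene at the future C3. The carbene carbon engages a benzylic ether C–H bond five atoms away in a concerted, asynchronous three-centre transition state with hydride-transfer character, so the C2–C3 bond forms and ring B closes as a 1,5-insertion, the ring size strongly preferred by such carbenes. The closest known reaction type is the dirhodium-carboxylate-catalysed enantioselective intramolecular C–H insertion of methyl 2-(2-benzyloxyphenyl)-2-diazoacetates to cis-2-aryl-2,3-dihydrobenzofuran-3-carboxylates. C2 is set by the chiral carboxylate ligands, which tell the two enantiotopic benzylic hydrogens apart. C3 arises cis to the aryl group as the kinetic result of the insertion geometry and is corrected in step 7. Site selectivity is needed against the acetal C–H bonds and against addition to the trimethoxyphenyl ring; it is secured because only the OCH2Ar group is ortho to the carbene-bearing carbon, its C–H bonds are activated by both the ether oxygen and the electron-rich aryl group, and an oxonium ylide would need a four-membered ring. Slow addition at low temperature keeps the diazo concentration low and holds back azine and carbene-dimer formation.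

**Step 7**
Reactants: 9 methyl (2S,3R)-5,6-bis(methoxymethoxy)-2-(3,4,5-trimethoxyphenyl)-2,3-dihydrobenzofuran-3-carboxylate
Product: 10 methyl (2S,3S)-5,6-bis(methoxymethoxy)-2-(3,4,5-trimethoxyphenyl)-2,3-dihydrobenzofuran-3-carboxylate (trans)
Conditions: NaOMe (0.3 equiv), MeOH, rt
Reagents that add atoms: none
Why: Base-mediated epimerisation through the ester enolate gives the thermodynamically favoured trans isomer, with aryl and ester on opposite faces. C2 is not at risk, because expulsion of the phenoxide from the enolate would be a 5-endo process in which the C2–O1 bond lies near the nodal plane of the enolate.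

**Step 8**
Reactants: 10 methyl (2S,3S)-5,6-bis(methoxymethoxy)-2-(3,4,5-trimethoxyphenyl)-2,3-dihydrobenzofuran-3-carboxylate
Product: 11 [(2S,3R)-5,6-bis(methoxymethoxy)-2-(3,4,5-trimethoxyphenyl)-2,3-dihydrobenzofuran-3-yl]methanol
Conditions: LiAlH4, THF, 0 °C
Reagents that add atoms: none
Why: Hydride reduction of the ester to the primary alcohol; acetals and aryl ethers are inert, and the change of descriptor at C3 is only a change of priorities.

**Step 9**
Reactants: 11 [(2S,3R)-5,6-bis(methoxymethoxy)-2-(3,4,5-trimethoxyphenyl)-2,3-dihydrobenzofuran-3-yl]methanol
Product: 12 [(2S,3R)-5,6-bis(methoxymethoxy)-2-(3,4,5-trimethoxyphenyl)-2,3-dihydrobenzofuran-3-yl]methyl 4-methylbenzenesulfonate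
Conditions: TsCl, Et3N, DMAP (cat.), CH2Cl2, 0 °C → rt
Reagents that add atoms: p-toluenesulfonyl chloride, Cc1ccc(cc1)S(Cl)(=O)=O
Why: Sulfonylation of the unhindered primary alcohol under nucleophilic catalysis; no stereocentre is involved.

**Step 10**
Reactants: 12 [(2S,3R)-5,6-bis(methoxymethoxy)-2-(3,4,5-trimethoxyphenyl)-2,3-dihydrobenzofuran-3-yl]methyl 4-methylbenzenesulfonate
Product: 13 (2S,3S)-5,6-bis(methoxymethoxy)-3-methyl-2-(3,4,5-trimethoxyphenyl)-2,3-dihydrobenzofuran
Conditions: LiBHEt3, THF, 0 °C → rt
Reagents that add atoms: none
Why: SN2 displacement of the primary tosylate by hydride gives the C3 methyl group; a strong nucleophile in a non-ionising solvent leaves no room for participation of the electron-rich ring A.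

**Step 11**
Reactants: 13 (2S,3S)-5,6-bis(methoxymethoxy)-3-methyl-2-(3,4,5-trimethoxyphenyl)-2,3-dihydrobenzofuran
Product: 14 (2S,3S)-3-methyl-2-(3,4,5-trimethoxyphenyl)-2,3-dihydrobenzofuran-5,6-diol
Conditions: HCl (1.25 M in MeOH), 0 °C → rt, Ar
Reagents that add atoms: none
Why: Acid-catalysed transacetalisation of the two aryl MOM ethers to the solvent; these cleave under dilute acid at room temperature, where the cyclic benzylic ether, which would have to ionise to a benzylic cation, should persist. The catechol is kept under argon and used at once.

**Step 12**
Reactants: 14 (2S,3S)-3-methyl-2-(3,4,5-trimethoxyphenyl)-2,3-dihydrobenzofuran-5,6-diol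
Product: 15 (2S,3S)-3-methyl-2-(3,4,5-trimethoxyphenyl)-2,3-dihydrobenzofuran-5,6-dione
Conditions: Ag2O, Na2SO4, Et2O, 0 °C, dark; filtration through Celite
Reagents that add atoms: none
Why: Two-electron oxidation of the catechol to the ortho-quinone under neutral, anhydrous, heterogeneous conditions; the trimethoxyphenyl ring is far harder to oxidise, and O1 stabilises the quinone as a vinylogous ester. The cold filtrate is used directly, so that tautomerisation through C3–H has no time to set in.

**Step 13**
Reactants: 15 (2S,3S)-3-methyl-2-(3,4,5-trimethoxyphenyl)-2,3-dihydrobenzofuran-5,6-dione; 16 diisopropyl allylboronate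
Product: 17 (2S,3S,5R)-5-allyl-5-hydroxy-3-methyl-2-(3,4,5-trimethoxyphenyl)-2,3-dihydrobenzofuran-6(5H)-one
Conditions: (S)-3,3′-Br2-BINOL (15 mol%), PhCF3/toluene 3:1, −35 °C; pH 7 buffer
Reagents that add atoms: none
Why: Proposed new method: the diol exchanges one isopropoxy group of 16, its free naphthol O–H hydrogen-bonds to a boronate oxygen and raises the Lewis acidity of boron, and the C5 carbonyl oxygen binds boron so that the allyl group is delivered through a closed chair-like six-membered transition state, which enforces 1,2-addition and lets the axially chiral diol choose the face, setting C5 by catalyst control. C5 rather than C6 should be attacked because C6=O is deactivated as the vinylogous ester of O1. The closest known reaction types are the 3,3′-disubstituted-BINOL-catalysed enantioselective allylboration of aryl and alkenyl ketones with this boronate and the uncatalysed 1,2-allylation of ortho-quinones by allylboron and allylindium reagents.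

**Step 14**
Reactants: 17 (2S,3S,5R)-5-allyl-5-hydroxy-3-methyl-2-(3,4,5-trimethoxyphenyl)-2,3-dihydrobenzofuran-6(5H)-one
Product: 18 (2S,3S,5R)-5-allyl-5-methoxy-3-methyl-2-(3,4,5-trimethoxyphenyl)-2,3-dihydrobenzofuran-6(5H)-one
Conditions: MeI, Ag2O, 4 Å MS, CH2Cl2, rt, dark
Reagents that add atoms: iodomethane, CI
Why: Purdie methylation of the ketol hydroxyl, whose acidity is raised by the neighbouring carbonyl. No discrete alkoxide is formed, so anionic oxy-Cope and ketol shifts are not opened, the soft electrophile spares the vinylogous ester oxygen, and room temperature avoids the thermal allyl shift from C5 to C3a.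

## Compound list

1 | methyl 2-(3,4-dihydroxyphenyl)acetate | COC(=O)Cc1ccc(O)c(O)c1 | starting material
2 | methyl 2-[3,4-bis(methoxymethoxy)phenyl]acetate | COC(=O)Cc1ccc(OCOC)c(OCOC)c1 | intermediate
3 | methyl 2-[2-bromo-4,5-bis(methoxymethoxy)phenyl]acetate | COC(=O)Cc1cc(OCOC)c(OCOC)cc1Br | intermediate
4 | methyl 2-[4,5-bis(methoxymethoxy)-2-(4,4,5,5-tetramethyl-1,3,2-dioxaborolan-2-yl)phenyl]acetate | COC(=O)Cc1cc(OCOC)c(OCOC)cc1B1OC(C)(C)C(C)(C)O1 | intermediate
5 | methyl 2-[2-hydroxy-4,5-bis(methoxymethoxy)phenyl]acetate | COC(=O)Cc1cc(OCOC)c(OCOC)cc1O | intermediate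
6 | 3,4,5-trimethoxybenzyl chloride | COc1cc(CCl)cc(OC)c1OC | starting material
7 | methyl 2-[4,5-bis(methoxymethoxy)-2-(3,4,5-trimethoxybenzyloxy)phenyl]acetate | COC(=O)Cc1cc(OCOC)c(OCOC)cc1OCc1cc(OC)c(OC)c(OC)c1 | intermediate
8 | methyl 2-diazo-2-[4,5-bis(methoxymethoxy)-2-(3,4,5-trimethoxybenzyloxy)phenyl]acetate | COC(=O)C(=[N+]=[N-])c1cc(OCOC)c(OCOC)cc1OCc1cc(OC)c(OC)c(OC)c1 | intermediate
9 | methyl (2S,3R)-5,6-bis(methoxymethoxy)-2-(3,4,5-trimethoxyphenyl)-2,3-dihydrobenzofuran-3-carboxylate (cis) | COCOc1cc2c(cc1OCOC)O[C@H](c1cc(OC)c(OC)c(OC)c1)[C@@H]2C(=O)OC | intermediate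
10 | methyl (2S,3S)-5,6-bis(methoxymethoxy)-2-(3,4,5-trimethoxyphenyl)-2,3-dihydrobenzofuran-3-carboxylate (trans) | COCOc1cc2c(cc1OCOC)O[C@H](c1cc(OC)c(OC)c(OC)c1)[C@H]2C(=O)OC | intermediate
11 | [(2S,3R)-5,6-bis(methoxymethoxy)-2-(3,4,5-trimethoxyphenyl)-2,3-dihydrobenzofuran-3-yl]methanol | COCOc1cc2c(cc1OCOC)O[C@H](c1cc(OC)c(OC)c(OC)c1)[C@H]2CO | intermediate
12 | [(2S,3R)-5,6-bis(methoxymethoxy)-2-(3,4,5-trimethoxyphenyl)-2,3-dihydrobenzofuran-3-yl]methyl 4-methylbenzenesulfonate | COCOc1cc2c(cc1OCOC)O[C@H](c1cc(OC)c(OC)c(OC)c1)[C@H]2COS(=O)(=O)c1ccc(C)cc1 | intermediate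
13 | (2S,3S)-5,6-bis(methoxymethoxy)-3-methyl-2-(3,4,5-trimethoxyphenyl)-2,3-dihydrobenzofuran | COCOc1cc2c(cc1OCOC)O[C@H](c1cc(OC)c(OC)c(OC)c1)[C@H]2C | intermediate
14 | (2S,3S)-3-methyl-2-(3,4,5-trimethoxyphenyl)-2,3-dihydrobenzofuran-5,6-diol | Oc1cc2c(cc1O)O[C@H](c1cc(OC)c(OC)c(OC)c1)[C@H]2C | intermediate
15 | (2S,3S)-3-methyl-2-(3,4,5-trimethoxyphenyl)-2,3-dihydrobenzofuran-5,6-dione | O=C1C=C2C(=CC1=O)O[C@H](c1cc(OC)c(OC)c(OC)c1)[C@H]2C | intermediate
16 | diisopropyl allylboronate (allyldiisopropoxyborane) | C=CCB(OC(C)C)OC(C)C | starting material
17 | (2S,3S,5R)-5-allyl-5-hydroxy-3-methyl-2-(3,4,5-trimethoxyphenyl)-2,3-dihydrobenzofuran-6(5H)-one | C=CC[C@@]1(O)C=C2C(=CC1=O)O[C@H](c1cc(OC)c(OC)c(OC)c1)[C@H]2C | intermediate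
18 | (2S,3S,5R)-5-allyl-5-methoxy-3-methyl-2-(3,4,5-trimethoxyphenyl)-2,3-dihydrobenzofuran-6(5H)-one | C=CC[C@@]1(OC)C=C2C(=CC1=O)O[C@H](c1cc(OC)c(OC)c(OC)c1)[C@H]2C | target

## Step count and least certain steps

Total step count: 14. Longest linear sequence: 14 steps (1 to 18); 6 and 16 enter as purchased side inputs. Quinone 15 and the dienones 17 and 18 are not stored and are kept at or below room temperature.

**Step 13 (allylation at C5).** The chiral diol may fail to discriminate the faces of a flat, doubly activated quinone carbonyl, since the uncatalysed addition of 16 to so electrophilic a ketone may compete even at low temperature. Loss of regiocontrol towards C6 and slow tautomerisation of the quinone during a long reaction are further risks. The fallback uses known chemistry and gives up reagent control. It sets out from 15, which is treated at −40 °C with allylindium sesquibromide, (C3H5)3In2Br3, preformed from indium powder and allyl bromide in DMF. This Barbier-type 1,2-allylation of ortho-quinones should give 17 together with its C5 epimer (2S,3S,5S)-5-allyl-5-hydroxy-3-methyl-2-(3,4,5-trimethoxyphenyl)-2,3-dihydrobenzofuran-6(5H)-one F1. The two are diastereomers and are separated by chromatography; the route is rejoined at 17.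

**Step 6 (key step).** Enantioselectivity may erode, because both the carbene-bearing ring and the benzylic ether are more electron-rich than in simple model substrates. The insertion transition state is then earlier and the ligand wall discriminates less well. Carbene dimerisation can also take over if the insertion is slow at −60 °C. The fallback replaces asymmetric catalysis by resolution. It sets out from 8, which is decomposed with achiral Rh2(OAc)4 in CH2Cl2 to racemic methyl cis-5,6-bis(methoxymethoxy)-2-(3,4,5-trimethoxyphenyl)-2,3-dihydrobenzofuran-3-carboxylate F2. This is equilibrated with NaOMe in MeOH to racemic methyl trans-5,6-bis(methoxymethoxy)-2-(3,4,5-trimethoxyphenyl)-2,3-dihydrobenzofuran-3-carboxylate F3. Preparative chromatography on a chiral stationary phase separates 10 from its enantiomer methyl (2R,3R)-5,6-bis(methoxymethoxy)-2-(3,4,5-trimethoxyphenyl)-2,3-dihydrobenzofuran-3-carboxylate F4, and the route is rejoined at 10.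

**Step 14 (O-methylation).** Alkylation of the hindered, hydrogen-bonded tertiary hydroxyl may stay incomplete, and long exposure invites the allyl shift from C5 to C3a. The fallback changes the mode of activation from silver-assisted alkylation to a Williamson etherification through the lithium alkoxide. It sets out from 17, which is treated with LiHMDS and MeI in THF/DMF at −78 → −20 °C and goes directly to 18. The tightly bound lithium counter-ion and the low temperature are meant to hold back the anionic oxy-Cope and ketol shifts. No new compound arises on this way (F0).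

**Step 11 (acetal cleavage).** Protonation may ionise the C2–O1 bond to the benzylic cation, with epimerisation at C2 or capture by methanol, and the electron-rich catechol may be air-oxidised. The fallback avoids Brønsted acid. It sets out from 13, which is treated with TMSOTf and 2,2′-bipyridyl in CH2Cl2 at 0 °C. The aryl acetals are converted through bipyridinium intermediates into (2S,3S)-3-methyl-2-(3,4,5-trimethoxyphenyl)-5,6-bis(trimethylsilyloxy)-2,3-dihydrobenzofuran F5, which is hydrolysed on aqueous work-up, and the route is rejoined at 14.

## Further compounds

F1 | step 13 | (2S,3S,5S)-5-allyl-5-hydroxy-3-methyl-2-(3,4,5-trimethoxyphenyl)-2,3-dihydrobenzofuran-6(5H)-one | C=CC[C@]1(O)C=C2C(=CC1=O)O[C@H](c1cc(OC)c(OC)c(OC)c1)[C@H]2C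
F2 | step 6 | racemic methyl cis-5,6-bis(methoxymethoxy)-2-(3,4,5-trimethoxyphenyl)-2,3-dihydrobenzofuran-3-carboxylate | COCOc1cc2c(cc1OCOC)O[C@H](c1cc(OC)c(OC)c(OC)c1)[C@@H]2C(=O)OC.COCOc1cc2c(cc1OCOC)O[C@@H](c1cc(OC)c(OC)c(OC)c1)[C@H]2C(=O)OC
F3 | step 6 | racemic methyl trans-5,6-bis(methoxymethoxy)-2-(3,4,5-trimethoxyphenyl)-2,3-dihydrobenzofuran-3-carboxylate | COCOc1cc2c(cc1OCOC)O[C@H](c1cc(OC)c(OC)c(OC)c1)[C@H]2C(=O)OC.COCOc1cc2c(cc1OCOC)O[C@@H](c1cc(OC)c(OC)c(OC)c1)[C@@H]2C(=O)OC
F4 | step 6 | methyl (2R,3R)-5,6-bis(methoxymethoxy)-2-(3,4,5-trimethoxyphenyl)-2,3-dihydrobenzofuran-3-carboxylate | COCOc1cc2c(cc1OCOC)O[C@@H](c1cc(OC)c(OC)c(OC)c1)[C@@H]2C(=O)OC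
F0 | step 14 | none | none
F5 | step 11 | (2S,3S)-3-methyl-2-(3,4,5-trimethoxyphenyl)-5,6-bis(trimethylsilyloxy)-2,3-dihydrobenzofuran | C[Si](C)(C)Oc1cc2c(cc1O[Si](C)(C)C)O[C@H](c1cc(OC)c(OC)c(OC)c1)[C@H]2C
A1 | alternative 1 | (6R)-6-allyl-3-ethoxy-6-methoxy-4-[(1S,2S)-1-(tert-butyldimethylsilyloxy)-1-(3,4,5-trimethoxyphenyl)propan-2-yl]cyclohexa-2,4-dien-1-one | C=CC[C@@]1(OC)C=C([C@H](C)[C@H](O[Si](C)(C)C(C)(C)C)c2cc(OC)c(OC)c(OC)c2)C(OCC)=CC1=O
A2 | alternative 1 | 2-[(1S,2S)-1-(tert-butyldimethylsilyloxy)-1-(3,4,5-trimethoxyphenyl)propan-2-yl]-4-methoxyhepta-2,6-dienoyl chloride (alkene geometry and C4 configuration immaterial) | O=C(Cl)C(=CC(OC)CC=C)[C@H](C)[C@H](O[Si](C)(C)C(C)(C)C)c1cc(OC)c(OC)c(OC)c1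
A3 | alternative 1 | ethoxyethyne | CCOC#C
A4 | alternative 2 | (2S,3S)-3-methyl-2-(3,4,5-trimethoxyphenyl)-2,3-dihydrobenzofuran-5,6-dione | O=C1C=C2C(=CC1=O)O[C@H](c1cc(OC)c(OC)c(OC)c1)[C@H]2C
A5 | alternative 2 | 4-[(1S,2S)-1-hydroxy-1-(3,4,5-trimethoxyphenyl)propan-2-yl]benzene-1,2-diol | O[C@H](c1cc(OC)c(OC)c(OC)c1)[C@@H](C)c1ccc(O)c(O)c1
A6 | alternative 3 | methyl (2S,3S)-6-benzyloxy-5-methoxy-2-(3,4,5-trimethoxyphenyl)-2,3-dihydrobenzofuran-3-carboxylate | COc1cc2c(cc1OCc1ccccc1)O[C@H](c1cc(OC)c(OC)c(OC)c1)[C@H]2C(=O)OC
A7 | alternative 3 | (2S)-7-benzyloxy-6-methoxy-2-(3,4,5-trimethoxyphenyl)chroman-4-one | COc1cc2c(cc1OCc1ccccc1)O[C@H](c1cc(OC)c(OC)c(OC)c1)CC2=O
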